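**Retrosynthetic overview**

1. Target 12 ⇐ 11 (loss of the two ring-B silyl groups) ⇐ acyclic, achiral enone 9: ring C is opened at O1–C2 and at C3–H. Forward, this is a desilylative oxa-Michael addition with enantioselective protonation at C3.
2. Enabling feature: O1 is a phenol oxygen on C8a, ortho to the C4 acyl group on C4a, so O1–C2–C3–C4(=O) is a β-aryloxy ketone and C2 can be a terminal methylene acceptor. C3 is a CH between C4=O and ring B (C1′), so its configuration can be written by protonating the C3=C4 enolate.
3. 9 ⇐ deoxybenzoin 8 + formaldehyde (C2). The C6 and C5′ prenyl groups ⇐ one double Stille coupling on dibromide 7.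
4. Rings A and B are the same 5-bromo-2,4-dioxygenated phenyl unit: the C3–C4 bond of 5 ⇐ two molecules of aldehyde 2, one as its tosylhydrazone (formyl C–H insertion); 2 ⇐ commercial 1.
5. Ring order: rings A and B are bought as one benzene building block used twice; ring C is the only ring made and is closed last (step 8).

Key step: step 8

Remark on the chemistry (assumption): the absolute sense of the alkaloid-controlled protonation in step 8 cannot be predicted with certainty. The route is written for the alkaloid pseudoenantiomer that delivers (3S).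

**Route**

Step 1
Reactants: 1 5-bromo-2,4-dihydroxybenzaldehyde
Product: 2 5-bromo-2,4-bis(methoxymethoxy)benzaldehyde
Conditions: MOMCl (3 equiv), i-Pr2NEt (4 equiv), CH2Cl2, 0 °C to reflux
Reagents that add atoms: chloromethyl methyl ether, COCCl
Why: O-alkylation of both phenols (acetal protection) should go to completion with excess reagent, the hydrogen-bonded 2-OH reacting last, and gives ethers that survive the basic 110 °C coupling of step 3.

Step 2
Reactants: 2 5-bromo-2,4-bis(methoxymethoxy)benzaldehyde (half of the material)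
Product: 3 (E)-N′-[5-bromo-2,4-bis(methoxymethoxy)benzylidene]-4-methylbenzenesulfonohydrazide
Conditions: TsNHNH2 (1.0 equiv), MeOH, rt
Reagents that add atoms: 4-methylbenzenesulfonohydrazide, Cc1ccc(cc1)S(=O)(=O)NN
Why: Condensation of an aryl aldehyde with tosylhydrazide to the (E)-N-tosylhydrazone is fast and needs no acid, so the MOM acetals should stay untouched.

Step 3
Reactants: 3 (E)-N′-[5-bromo-2,4-bis(methoxymethoxy)benzylidene]-4-methylbenzenesulfonohydrazide; 2 5-bromo-2,4-bis(methoxymethoxy)benzaldehyde (second half)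
Product: 5 1,2-bis[5-bromo-2,4-bis(methoxymethoxy)phenyl]ethan-1-one, via aryldiazomethane 4 (not isolated)
Conditions: K2CO3 (2 equiv), 1,4-dioxane, 110 °C
Reagents that add atoms: none
Why: Bamford–Stevens release of aryldiazomethane 4, its addition to the aldehyde carbon of 2 and a 1,2-hydride shift with loss of N2 (formal formyl C–H insertion, a known ketone synthesis from N-tosylhydrazones and aryl aldehydes) should give the deoxybenzoin, and because both partners carry the same aryl group the bromine positions of both rings are fixed by the starting material.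

Step 4
Reactants: 5 1,2-bis[5-bromo-2,4-bis(methoxymethoxy)phenyl]ethan-1-one
Product: 6 1,2-bis(5-bromo-2,4-dihydroxyphenyl)ethan-1-one
Conditions: 3 M aq HCl, MeOH–THF, 50 °C
Reagents that add atoms: none
Why: Acid-catalysed acetal methanolysis should remove all four MOM groups at a stage with no prenyl group and no stereocentre, and the ketone, deactivated by the chelating 2-OH, should not condense with the 2′-OH under these mild conditions.

Step 5
Reactants: 6 1,2-bis(5-bromo-2,4-dihydroxyphenyl)ethan-1-one
Product: 7 1,2-bis[5-bromo-2,4-bis(tert-butyldimethylsilyloxy)phenyl]ethan-1-one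
Conditions: TBSCl (6 equiv), imidazole (10 equiv), DMAP (cat.), DMF, 50 °C
Reagents that add atoms: tert-butyldimethylsilyl chloride, CC(C)(C)[Si](C)(C)Cl
Why: Silyl ether formation on all four phenols (heating and DMAP for the chelated 2-OH) installs groups that are stable to Pd(0) and to mild acid but labile to fluoride, which is the trigger the key step uses.

Step 6
Reactants: 7 1,2-bis[5-bromo-2,4-bis(tert-butyldimethylsilyloxy)phenyl]ethan-1-one
Product: 8 1,2-bis[2,4-bis(tert-butyldimethylsilyloxy)-5-(3-methylbut-2-en-1-yl)phenyl]ethan-1-one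
Conditions: tributyl(prenyl)stannane (3 equiv), Pd(PPh3)4 (10 mol%), toluene, 110 °C
Reagents that add atoms: tributyl(3-methylbut-2-en-1-yl)stannane, CCCC[Sn](CCCC)(CCCC)CC=C(C)C
Why: Double Stille coupling under neutral, fluoride-free conditions should replace both aryl bromides by prenyl groups with transfer through the α-carbon of the allylstannane, and the two equivalent ortho-silyloxy bromides let both side chains be installed in one operation.

Step 7
Reactants: 8 1,2-bis[2,4-bis(tert-butyldimethylsilyloxy)-5-(3-methylbut-2-en-1-yl)phenyl]ethan-1-one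
Product: 9 1,2-bis[2,4-bis(tert-butyldimethylsilyloxy)-5-(3-methylbut-2-en-1-yl)phenyl]prop-2-en-1-one
Conditions: (CH2O)n (3 equiv), i-Pr2NH·TFA (1 equiv), TFA (10 mol%), THF, reflux
Reagents that add atoms: formaldehyde (as paraformaldehyde), C=O
Why: Mannich-type α-methylenation (aminomethylation of the benzylic ketone enol, then elimination of the secondary amine) is a known route to 1,2-diarylprop-2-en-1-ones, its mildly acidic medium should leave the aryl silyl ethers in place, and the still-silylated O8a cannot yet add to the new C2 methylene.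

Step 8
Reactants: 9 1,2-bis[2,4-bis(tert-butyldimethylsilyloxy)-5-(3-methylbut-2-en-1-yl)phenyl]prop-2-en-1-one
Product: 11 (3S)-3-[2,4-bis(tert-butyldimethylsilyloxy)-5-(3-methylbut-2-en-1-yl)phenyl]-7-hydroxy-6-(3-methylbut-2-en-1-yl)-2,3-dihydro-4H-chromen-4-one, via ring-A phenol enone 10 (not isolated)
Conditions: (DHQD)2AQN or (DHQ)2AQN (20 mol%, the one that furnishes 3S), PhCOF (2.2 equiv, slow addition), EtOH (4 equiv), DMF–THF, −20 °C
Reagents that add atoms: none
Why: Proposed new method: alkaloid-catalysed ethanolysis of PhCOF releases HF slowly, the alkaloid·HF salt cleaves the two acyl-activated ring-A O–Si bonds of 9 (ortho and para to C4=O) to give 10, the C8a–OH of 10 (held next to C4=O by its hydrogen bond) adds to the unsubstituted C2 terminus under general-base catalysis by the quinuclidine nitrogen, and the resulting C3=C4 enolate is C-protonated inside its ion pair with the quinuclidinium N–H. The closest known reactions are the cinchona alkaloid/latent-HF enantioselective protonation of silyl enol ethers of 2-substituted 1-tetralones and 3-substituted chroman-4-ones, which passes through the same enolate–alkaloidium ion pair, and the base-mediated cyclisation of 2′-hydroxy-α-methylenedeoxybenzoins to racemic isoflavanones (conjugate addition–enantioselective protonation). Ring C closes by 6-endo-trig oxa-Michael formation of the O1–C2 bond. The C3 stereocentre is created in the protonation and is under catalyst control (one enolate face shielded by the alkaloid, reinforced by the bulky, twisted 2′-OTBS aryl group on C3), with the choice between the pseudoenantiomeric alkaloids as the lever for the absolute sense. The step needs ring-A over ring-B desilylation (secured by the C4 carbonyl, which makes the ring-A phenoxides the better leaving groups), O1 over O2′ attack (O2′ is still silylated and would need a 5-endo closure) and ion-pair protonation over background protonation (secured by slow HF release, excess EtOH that consumes PhCOF, low temperature and the absence of any achiral ammonium ion). The product should not re-enolise because the medium stays weakly acidic.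

Step 9
Reactants: 11 (3S)-3-[2,4-bis(tert-butyldimethylsilyloxy)-5-(3-methylbut-2-en-1-yl)phenyl]-7-hydroxy-6-(3-methylbut-2-en-1-yl)-2,3-dihydro-4H-chromen-4-one
Product: 12 (3S)-3-[2,4-dihydroxy-5-(3-methylbut-2-en-1-yl)phenyl]-7-hydroxy-6-(3-methylbut-2-en-1-yl)-2,3-dihydro-4H-chromen-4-one
Conditions: TBAF (2.5 equiv), AcOH (3 equiv), THF, 0 °C
Reagents that add atoms: none
Why: Fluoride cleavage of the two remaining aryl silyl ethers buffered with acetic acid should be fast at 0 °C and never creates a basic phenoxide/fluoride medium, so C3 is not enolised and the prenyl groups and the 2′-hydroxy ketone are not exposed to strong acid.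

**Compound list**

1 | 5-bromo-2,4-dihydroxybenzaldehyde | O=Cc1cc(Br)c(O)cc1O | starting material
2 | 5-bromo-2,4-bis(methoxymethoxy)benzaldehyde | COCOc1cc(OCOC)c(Br)cc1C=O | intermediate
3 | (E)-N′-[5-bromo-2,4-bis(methoxymethoxy)benzylidene]-4-methylbenzenesulfonohydrazide | COCOc1cc(OCOC)c(Br)cc1/C=N/NS(=O)(=O)c1ccc(C)cc1 | intermediate
4 | 1-bromo-5-(diazomethyl)-2,4-bis(methoxymethoxy)benzene | COCOc1cc(OCOC)c(Br)cc1C=[N+]=[N-] | intermediate (not isolated)
5 | 1,2-bis[5-bromo-2,4-bis(methoxymethoxy)phenyl]ethan-1-one | COCOc1cc(OCOC)c(Br)cc1C(=O)Cc1cc(Br)c(OCOC)cc1OCOC | intermediate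
6 | 1,2-bis(5-bromo-2,4-dihydroxyphenyl)ethan-1-one | Oc1cc(O)c(Br)cc1C(=O)Cc1cc(Br)c(O)cc1O | intermediate
7 | 1,2-bis[5-bromo-2,4-bis(tert-butyldimethylsilyloxy)phenyl]ethan-1-one | CC(C)(C)[Si](C)(C)Oc1cc(O[Si](C)(C)C(C)(C)C)c(Br)cc1C(=O)Cc1cc(Br)c(O[Si](C)(C)C(C)(C)C)cc1O[Si](C)(C)C(C)(C)C | intermediate
8 | 1,2-bis[2,4-bis(tert-butyldimethylsilyloxy)-5-(3-methylbut-2-en-1-yl)phenyl]ethan-1-one | CC(C)(C)[Si](C)(C)Oc1cc(O[Si](C)(C)C(C)(C)C)c(CC=C(C)C)cc1C(=O)Cc1cc(CC=C(C)C)c(O[Si](C)(C)C(C)(C)C)cc1O[Si](C)(C)C(C)(C)C | intermediate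
9 | 1,2-bis[2,4-bis(tert-butyldimethylsilyloxy)-5-(3-methylbut-2-en-1-yl)phenyl]prop-2-en-1-one | CC(C)(C)[Si](C)(C)Oc1cc(O[Si](C)(C)C(C)(C)C)c(CC=C(C)C)cc1C(=O)C(=C)c1cc(CC=C(C)C)c(O[Si](C)(C)C(C)(C)C)cc1O[Si](C)(C)C(C)(C)C | intermediate
10 | 2-[2,4-bis(tert-butyldimethylsilyloxy)-5-(3-methylbut-2-en-1-yl)phenyl]-1-[2,4-dihydroxy-5-(3-methylbut-2-en-1-yl)phenyl]prop-2-en-1-one | Oc1cc(O)c(CC=C(C)C)cc1C(=O)C(=C)c1cc(CC=C(C)C)c(O[Si](C)(C)C(C)(C)C)cc1O[Si](C)(C)C(C)(C)C | intermediate (not isolated)
11 | (3S)-3-[2,4-bis(tert-butyldimethylsilyloxy)-5-(3-methylbut-2-en-1-yl)phenyl]-7-hydroxy-6-(3-methylbut-2-en-1-yl)-2,3-dihydro-4H-chromen-4-one | CC(C)=CCc1cc2c(cc1O)OC[C@H](c1cc(CC=C(C)C)c(O[Si](C)(C)C(C)(C)C)cc1O[Si](C)(C)C(C)(C)C)C2=O | intermediate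
12 | (3S)-3-[2,4-dihydroxy-5-(3-methylbut-2-en-1-yl)phenyl]-7-hydroxy-6-(3-methylbut-2-en-1-yl)-2,3-dihydro-4H-chromen-4-one | CC(C)=CCc1cc2c(cc1O)OC[C@H](c1cc(CC=C(C)C)c(O)cc1O)C2=O | target

Total step count: 9. Longest linear sequence: 9 steps (1 to 12; one building block, used twice in step 3).

**Steps most likely to fail**

1. Step 8 (proposed new method). What may go wrong: loss of facial control in the C3 protonation (background protonation of the enolate by free HF or by the liberated phenols, or premature loss of the 2′-silyl group), and O-benzoylation of the liberated phenols by PhCOF. Fallback with known chemistry, from 9 back to 11: 9 is cyclised without stereocontrol with Et3N·3HF (THF, 0 °C; fluoride/base-mediated isoflavanone closure) to racemic 3-[2,4-bis(tert-butyldimethylsilyloxy)-5-prenylphenyl]-7-hydroxy-6-prenylchroman-4-one F1. F1 is converted with LiHMDS (2.2 equiv) and TMSCl (THF, −78 °C) into the 4,7-bis(trimethylsilyloxy)-2H-chromene F2. F2 is protonated with a BINOL-derived N-triflyl thiophosphoramide (5 mol%) and phenol as stoichiometric proton source in toluene (catalytic enantioselective protonation of silyl enol ethers of 2-aryl cyclic ketones). Methanolic work-up, which also removes the aryl O–SiMe3 group, should return 11.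

2. Step 3. What may go wrong: dimerisation of the diazo intermediate (azine, stilbene) or its thermal loss of N2 before it adds to the electron-rich, hindered aldehyde, and aryl instead of hydride migration in the adduct. Fallback from 2 back to 5: McMurry homocoupling of 2 (TiCl4, Zn, pyridine, THF, reflux) to the C2-symmetric (E)-1,2-bis[5-bromo-2,4-bis(methoxymethoxy)phenyl]ethene F3. Hydroboration–oxidation (BH3·THF; then NaOH, H2O2), which can give only one regioisomer because the alkene is symmetric, leads to 1,2-bis[5-bromo-2,4-bis(methoxymethoxy)phenyl]ethan-1-ol F4. Oxidation with DMP (CH2Cl2, NaHCO3) gives 5.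

3. Step 6. What may go wrong: slow oxidative addition at the two electron-rich C–Br bonds flanked by OTBS groups (incomplete, mono-coupled material), and transfer of the prenyl group through its γ-carbon (reverse-prenyl isomer). Fallback from 7 back to 8: double Suzuki–Miyaura allylation with allylboronic acid pinacol ester (Pd(OAc)2/SPhos, anhydrous K3PO4, toluene, 80 °C; no α/γ ambiguity) to 1,2-bis[5-allyl-2,4-bis(tert-butyldimethylsilyloxy)phenyl]ethan-1-one F5. Cross-metathesis with 2-methyl-2-butene (second-generation Ru benzylidene catalyst, CH2Cl2, 40 °C) then converts both allyl groups into prenyl groups and gives 8.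

**Further compounds**

F1 | step 8 | rac-3-[2,4-bis(tert-butyldimethylsilyloxy)-5-(3-methylbut-2-en-1-yl)phenyl]-7-hydroxy-6-(3-methylbut-2-en-1-yl)-2,3-dihydro-4H-chromen-4-one | CC(C)=CCc1cc2c(cc1O)OCC(c1cc(CC=C(C)C)c(O[Si](C)(C)C(C)(C)C)cc1O[Si](C)(C)C(C)(C)C)C2=O
F2 | step 8 | 3-[2,4-bis(tert-butyldimethylsilyloxy)-5-(3-methylbut-2-en-1-yl)phenyl]-6-(3-methylbut-2-en-1-yl)-4,7-bis(trimethylsilyloxy)-2H-chromene | CC(C)=CCc1cc2c(cc1O[Si](C)(C)C)OCC(c1cc(CC=C(C)C)c(O[Si](C)(C)C(C)(C)C)cc1O[Si](C)(C)C(C)(C)C)=C2O[Si](C)(C)C
F3 | step 3 | (E)-1,2-bis[5-bromo-2,4-bis(methoxymethoxy)phenyl]ethene | COCOc1cc(OCOC)c(Br)cc1/C=C/c1cc(Br)c(OCOC)cc1OCOC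
F4 | step 3 | rac-1,2-bis[5-bromo-2,4-bis(methoxymethoxy)phenyl]ethan-1-ol | COCOc1cc(OCOC)c(Br)cc1C(O)Cc1cc(Br)c(OCOC)cc1OCOC
F5 | step 6 | 1,2-bis[5-allyl-2,4-bis(tert-butyldimethylsilyloxy)phenyl]ethan-1-one | CC(C)(C)[Si](C)(C)Oc1cc(O[Si](C)(C)C(C)(C)C)c(CC=C)cc1C(=O)Cc1cc(CC=C)c(O[Si](C)(C)C(C)(C)C)cc1O[Si](C)(C)C(C)(C)C
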